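**Plan**

1. Numbering (germacranolide): carbocycle C1–C10 (C2 ketone, C4=C5, C6–O, C7, C8–OAc, C10=C14), lactone C11(=C13)–C12, C15 = CH2OAc on C4.
2. Cuts, in retrosynthetic order: C11=C13 (kept as a Me2NH adduct); C2=O back to C2–NO2 (Nef); the carbocycle at C2–C3 (C2 nitronate onto an allylpalladium unit C3–C4–C5); C2–N back to C2–Br; C7–C8 together with C11=C13 (Barbier addition of a 3-(bromomethyl)butenolide to an aldehyde); the butenolide C7=C11 (ring-closing metathesis); C4=C5 back to a C4 ketone.
3. Enabling feature: C4 bears two oxygenated methylenes (ring carbon C3 and C15–OAc), and C2 is a carbonyl next to the allylic C3. The precursor can therefore be a 2-alkylidene-propane-1,3-diyl diacetate with two identical arms (no olefin geometry to build; the unused arm is the C15 acetate), closed by an acyl-anion equivalent at C2.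
4. Forward order: lactone ring first (step 6); then the C8–C2 side chain with the methylene lactone (step 10); then the ten-membered carbocycle (step 14); then ketone release and unmasking.
5. Stereochemistry: C6 from lipase resolution of a dienol; C7 by addition anti to the C6 substituent of the butenolide; C8 by a chair transition state of the ring-locked E-allylzinc; C4=C5 geometry from the syn-allyl palladium complex in the ring closure.

Key step: step 14

Remark: C11 (compounds 19–23) and C2 (compounds 20, 21) are transient stereocentres, carried as epimer mixtures and drawn without configuration; steps 16 and 15 erase them.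

**Route**

Step 1
Reactants: 1 1,3-diacetoxyacetone (2-oxopropane-1,3-diyl diacetate); 2 vinylmagnesium bromide
Product: 3 2-hydroxy-2-vinylpropane-1,3-diyl diacetate
Conditions: 2 (1.05 equiv), CeCl3, THF, −78 °C; AcOH quench at −78 °C
Reagents that add atoms: none
Why: Grignard 1,2-addition to the strongly activated α,α′-diacyloxy ketone should outrun attack on the acetates at −78 °C, with CeCl3 suppressing enolisation; no stereocentre is formed.

Step 2
Reactants: 3 2-hydroxy-2-vinylpropane-1,3-diyl diacetate
Product: 4 4-acetoxy-3-(acetoxymethyl)but-2-enal
Conditions: pyridinium chlorochromate [C5H5NH][CrO3Cl] (2.5 equiv), 4 Å MS, CH2Cl2, rt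
Reagents that add atoms: pyridinium chlorochromate ([O-][Cr](=O)(=O)Cl.c1cc[nH+]cc1)
Why: Babler–Dauben oxidative transposition, in which the hexavalent chromium ester of the tertiary vinyl carbinol undergoes a [3,3] shift to the primary allylic chromate (its oxygen comes from the reagent) and is oxidised to the enal; the two identical acetoxymethyl groups on C4 mean the new C4=C5 bond has no E/Z isomers.

Step 3
Reactants: 4 4-acetoxy-3-(acetoxymethyl)but-2-enal; 2 vinylmagnesium bromide
Product: 5 rac-2-(2-hydroxybut-3-en-1-ylidene)propane-1,3-diyl diacetate
Conditions: 2 (1.05 equiv), THF, −78 °C; AcOH quench at −78 °C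
Reagents that add atoms: none
Why: 1,2-addition of a vinyl Grignard reagent to an enal should give the racemic bis-allylic alcohol, whose carbinol carbon (C6) is resolved in the next step.

Step 4
Reactants: 5 rac-2-(2-hydroxybut-3-en-1-ylidene)propane-1,3-diyl diacetate
Product: 6 (S)-2-(2-hydroxybut-3-en-1-ylidene)propane-1,3-diyl diacetate
Conditions: Candida antarctica lipase B (immobilised), vinyl acetate, t-BuOMe, 30 °C, stopped just past half conversion; chromatography
Reagents that add atoms: none
Why: Lipase-catalysed kinetic resolution by transesterification; by the empirical size rule for secondary alcohols (large = trisubstituted alkenyl, medium = vinyl) the R alcohol should be acetylated, and the recovered S alcohol has the C6 configuration of the target.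

Step 5
Reactants: 6 (S)-2-(2-hydroxybut-3-en-1-ylidene)propane-1,3-diyl diacetate; 7 2-(bromomethyl)acrylic acid
Product: 9 (S)-1-[3-acetoxy-2-(acetoxymethyl)prop-1-en-1-yl]allyl 2-(bromomethyl)acrylate, via 2-(bromomethyl)acryloyl chloride 8 (not isolated)
Conditions: 7, (COCl)2, cat. DMF, CH2Cl2, 0 °C → rt; then 6, 2,6-lutidine, CH2Cl2, −20 → 0 °C
Reagents that add atoms: none
Why: Esterification of the secondary alcohol by the acid chloride with a hindered pyridine base that should not displace the allylic bromide; the C6 configuration is untouched.

Step 6
Reactants: 9 (S)-1-[3-acetoxy-2-(acetoxymethyl)prop-1-en-1-yl]allyl 2-(bromomethyl)acrylate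
Product: 10 (R)-3-(bromomethyl)-5-[3-acetoxy-2-(acetoxymethyl)prop-1-en-1-yl]furan-2(5H)-one
Conditions: second-generation Hoveyda–Grubbs catalyst RuCl2(H2IMes)(=CH–C6H4–2-OiPr) (5 mol %), toluene (0.01 M), 80 °C, argon sparge
Reagents that add atoms: none
Why: Ring-closing metathesis of an acrylate of an allylic alcohol: the ruthenium alkylidene loads on the monosubstituted vinyl group and closes the five-membered butenolide onto the 1,1-disubstituted acrylate olefin with loss of ethylene, while the trisubstituted C4=C5 olefin stays inert and C6 is unaffected.

Step 7
Reactants: 11 3-methylbut-3-en-1-ol; 12 paraformaldehyde (as formaldehyde)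
Product: 13 3-methylenepentane-1,5-diol
Conditions: n-BuLi (2.2 equiv), TMEDA, Et2O, 0 °C → rt; then 12, −78 °C → rt; H2O
Reagents that add atoms: none
Why: Alkoxide-directed allylic lithiation of the homoallylic alcohol gives the dianion, which is hydroxymethylated at the former methyl carbon; no stereocentre.

Step 8
Reactants: 13 3-methylenepentane-1,5-diol
Product: 14 5-bromo-3-methylenepentan-1-ol
Conditions: CBr4 (1.0 equiv), PPh3 (1.0 equiv), CH2Cl2, 0 °C; monobromide separated, unreacted diol recycled
Reagents that add atoms: carbon tetrabromide (BrC(Br)(Br)Br)
Why: Appel reaction run as a monofunctionalisation of the symmetric diol under neutral conditions that should leave the 1,1-disubstituted olefin alone.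

Step 9
Reactants: 14 5-bromo-3-methylenepentan-1-ol
Product: 15 5-bromo-3-methylenepentanal
Conditions: Dess–Martin periodinane, NaHCO3, CH2Cl2, 0 °C; crude aldehyde used at once
Reagents that add atoms: none
Why: Dess–Martin oxidation under buffered neutral conditions should give the β,γ-unsaturated aldehyde without moving the olefin into conjugation.

Step 10
Reactants: 10 (R)-3-(bromomethyl)-5-[3-acetoxy-2-(acetoxymethyl)prop-1-en-1-yl]furan-2(5H)-one; 15 5-bromo-3-methylenepentanal
Product: 16 (6R,7R,8S in target numbering) 5-[3-acetoxy-2-(acetoxymethyl)prop-1-enyl]-4-(5-bromo-1-hydroxy-3-methylenepentyl)-3-methylenedihydrofuran-2(3H)-one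
Conditions: Zn dust, 15 (1.5 equiv), THF/sat. aq NH4Cl (2:1), 0 °C → rt
Reagents that add atoms: none
Why: Barbier-type zinc allylation with allylic transposition, the reaction type known for 3-(bromomethyl)furan-2(5H)-ones: the allylzinc bonds through ring carbon C7 on the face anti to the C6 alkenyl group (6,7-trans lactone, C11=C13 formed at the same time), and because the ring holds C6 trans to the CH2Zn terminus (an E-type allylmetal) a chair Zimmerman–Traxler transition state with the aldehyde chain equatorial should give the 7,8-anti adduct, which is the 8S configuration of the target.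

Step 11
Reactants: 16 hydroxy bromide (as above)
Product: 17 C8 acetate of 16
Conditions: Ac2O, pyridine, cat. DMAP, CH2Cl2, 0 °C
Reagents that add atoms: acetic anhydride (CC(=O)OC(C)=O)
Why: Standard acetylation installs the C8 acetate of the target with retention and blocks translactonisation onto C8–OH.

Step 12
Reactants: 17 C8 acetate (bromide)
Product: 18 nitro compound (Br of 17 replaced by NO2 at C2)
Conditions: AgNO2 (1.5 equiv), Et2O, 0 °C → rt, dark
Reagents that add atoms: silver nitrite ([Ag+].[O-]N=O)
Why: Victor Meyer reaction, in which nitrite on monovalent silver displaces the primary bromide at nitrogen to give the primary nitroalkane that makes C2 an acyl-anion equivalent; the neutral medium leaves the methylene lactone and the acetates untouched.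

Step 13
Reactants: 18 nitro compound
Product: 19 dimethylamine adduct of 18 (3-(dimethylaminomethyl) lactone, C11 epimers)
Conditions: Me2NH (2 M in THF, 1.5 equiv), THF, 0 °C; volatiles removed
Reagents that add atoms: dimethylamine (CNC)
Why: Aza-Michael addition masks C13, the only strong Michael acceptor, so that the C2 nitronate needed in steps 14 and 15 cannot add to it; the β-amino lactone is stable to base and the new C11 centre is inconsequential.

Step 14
Reactants: 19 amine-masked nitro bis(allylic acetate)
Product: 20 macrocyclic nitro compound (ten-membered carbocycle, 2-nitro, ring-trans C4=C5, C15–OAc, C8–OAc, masked lactone; C2 epimers)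
Conditions: Pd(PPh3)4 (10 mol %), Cs2CO3 (1.5 equiv), THF/DMSO (20:1), 40 °C, slow addition of 19 to 0.003 M final concentration
Reagents that add atoms: none
Why: Proposed new method: zerovalent palladium ionises one of the two acetoxymethyl groups on C4 to a cationic η3-allyl complex (C3–C4–C5), and the caesium nitronate of C2 attacks its CH2 terminus C3 on the face opposite the metal, forming the C2–C3 bond and the carbocycle in one irreversible event; the closest known reaction types are the palladium-catalysed C-allylation of nitroalkane anions and the Tsuji–Trost macrocyclisation of stabilised carbanions onto allylic acetates. The ten-membered ring closes in the endo sense with respect to the allyl unit (attack at the distal terminus C3, C4=C5 inside the ring) and not by eight-membered exo attack at the substituted terminus C5, because soft nucleophiles prefer the unsubstituted terminus and the larger ring. The only new stereocentre, C2, is not controlled and is destroyed in step 15; the stereo-element that matters is the C4=C5 geometry, which is decided by which acetate leaves: ionisation of the arm trans to C6 gives the syn-allyl complex with the branched C6 pointing away from the metal, and attack at that arm leaves the other acetoxymethyl group (C15) cis to C6 as in the target, whereas ionisation of the cis arm would force C6 into the crowded anti position. Because the two arms are identical, no olefin geometry has to be built beforehand and the arm that does not react is already the C15 acetate of the target. The step also needs C- over O-allylation (normal for nitronates with allylpalladium electrophiles), reaction of the primary allylic acetates in preference to the secondary allylic lactone C6–O bond (which would give a 1,1,3-trisubstituted allyl complex), and cyclisation over oligomerisation, the last secured by slow addition at high dilution; the amine mask keeps the nitronate from adding to C13.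

Step 15
Reactants: 20 macrocyclic nitro compound
Product: 22 macrocyclic C2 ketone with masked lactone, via nitronate DBU-H salt 21 (not isolated)
Conditions: DBU (1.1 equiv), THF, 0 °C; then aq TiCl3 (4.5 equiv), NH4OAc buffer (pH 5–6), THF/H2O, 0 °C → rt; cold NaHCO3 to pH 8, extraction, used directly
Reagents that add atoms: water (O)
Why: Nef reaction in its reductive buffered form: the pre-formed nitronate is reduced by trivalent titanium to the imine, which hydrolyses at pH 5–6 to the C2 ketone without the strong acid or base that would move the C10=C14 or C4=C5 double bond into conjugation; the C2 stereocentre disappears.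

Step 16
Reactants: 22 macrocyclic ketone with masked lactone
Product: 24 CNP0183179.1 (target), via trimethylammonium iodide 23 (not isolated)
Conditions: MeI (excess), MeCN, rt; evaporate; then sat. aq NaHCO3/EtOAc, rt
Reagents that add atoms: none
Why: Exhaustive N-methylation followed by E1cB (Hofmann-type) elimination of trimethylamine across C11–C13 is the classical unmasking of amine-protected α-methylene lactones; only H11 is β to nitrogen, so only the exocyclic olefin can form and both C11 epimers converge.

**Compound list**

1 | 1,3-diacetoxyacetone | CC(=O)OCC(=O)COC(C)=O | starting material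
2 | vinylmagnesium bromide | C=C[Mg]Br | starting material
3 | 2-hydroxy-2-vinylpropane-1,3-diyl diacetate | CC(=O)OCC(O)(C=C)COC(C)=O | intermediate
4 | 4-acetoxy-3-(acetoxymethyl)but-2-enal | CC(=O)OCC(COC(C)=O)=CC=O | intermediate
5 | rac-2-(2-hydroxybut-3-en-1-ylidene)propane-1,3-diyl diacetate | C=CC(O)C=C(COC(C)=O)COC(C)=O | intermediate
6 | (S)-2-(2-hydroxybut-3-en-1-ylidene)propane-1,3-diyl diacetate | C=C[C@H](O)C=C(COC(C)=O)COC(C)=O | intermediate
7 | 2-(bromomethyl)acrylic acid | C=C(CBr)C(=O)O | starting material
8 | 2-(bromomethyl)acryloyl chloride | C=C(CBr)C(Cl)=O | intermediate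
9 | (S)-1-[3-acetoxy-2-(acetoxymethyl)prop-1-en-1-yl]allyl 2-(bromomethyl)acrylate | C=C[C@H](OC(=O)C(=C)CBr)C=C(COC(C)=O)COC(C)=O | intermediate
10 | (R)-3-(bromomethyl)-5-[3-acetoxy-2-(acetoxymethyl)prop-1-en-1-yl]furan-2(5H)-one | BrCC1=C[C@@H](C=C(COC(C)=O)COC(C)=O)OC1=O | intermediate
11 | 3-methylbut-3-en-1-ol | CC(=C)CCO | starting material
12 | paraformaldehyde (formaldehyde) | C=O | starting material
13 | 3-methylenepentane-1,5-diol | C=C(CCO)CCO | intermediate
14 | 5-bromo-3-methylenepentan-1-ol | C=C(CCO)CCBr | intermediate
15 | 5-bromo-3-methylenepentanal | C=C(CC=O)CCBr | intermediate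
16 | (6R,7R,8S) 5-[3-acetoxy-2-(acetoxymethyl)prop-1-enyl]-4-(5-bromo-1-hydroxy-3-methylenepentyl)-3-methylenedihydrofuran-2(3H)-one | BrCCC(=C)C[C@H](O)[C@H]1C(=C)C(=O)O[C@@H]1C=C(COC(C)=O)COC(C)=O | intermediate
17 | C8 acetate of 16 | BrCCC(=C)C[C@H](OC(C)=O)[C@H]1C(=C)C(=O)O[C@@H]1C=C(COC(C)=O)COC(C)=O | intermediate
18 | C2 nitro compound (nitro in place of bromine in 17) | [O-][N+](=O)CCC(=C)C[C@H](OC(C)=O)[C@H]1C(=C)C(=O)O[C@@H]1C=C(COC(C)=O)COC(C)=O | intermediate
19 | dimethylamine adduct of 18 (C11 epimers) | [O-][N+](=O)CCC(=C)C[C@H](OC(C)=O)[C@H]1C(CN(C)C)C(=O)O[C@@H]1C=C(COC(C)=O)COC(C)=O | intermediate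
20 | macrocyclic 2-nitro compound with amine-masked lactone (C2 and C11 epimers) | C=C1CC([N+](=O)[O-])C/C(COC(C)=O)=C/[C@H]2OC(=O)C(CN(C)C)[C@@H]2[C@@H](OC(C)=O)C1 | intermediate
21 | nitronate of 20 as DBU-H salt | C=C1CC(=[N+]([O-])[O-])C/C(COC(C)=O)=C/[C@H]2OC(=O)C(CN(C)C)[C@@H]2[C@@H](OC(C)=O)C1.C3CCC4=[NH+]CCCN4CC3 | intermediate
22 | macrocyclic C2 ketone with amine-masked lactone | C=C1CC(=O)C/C(COC(C)=O)=C/[C@H]2OC(=O)C(CN(C)C)[C@@H]2[C@@H](OC(C)=O)C1 | intermediate
23 | trimethylammonium iodide of 22 | C=C1CC(=O)C/C(COC(C)=O)=C/[C@H]2OC(=O)C(C[N+](C)(C)C)[C@@H]2[C@@H](OC(C)=O)C1.[I-] | intermediate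
24 | CNP0183179.1, (6R,7R,8S)-8,15-diacetoxy-2-oxogermacra-4,10(14),11(13)-trien-12,6-olide with ring-trans C4=C5 | C=C1CC(=O)C/C(COC(C)=O)=C/[C@H]2OC(=O)C(=C)[C@@H]2[C@@H](OC(C)=O)C1 | target

**Step count and risks**

Total: 16 steps. Longest linear sequence: 13 steps (steps 1–6 and 10–16); steps 7–9 are a convergent branch.

Steps most likely to fail:

Step 14 (proposed new method). What may go wrong: oligomerisation and O-allylation overtaking the slow ten-membered ring closure of the weakly nucleophilic, singly stabilised nitronate, with some ionisation through the arm cis to C6. Fallback with known chemistry, setting out from 17 and coming back at 20: dimethylamine (1 equiv, −20 °C) adds to the methylene lactone of 17 to give the amino bromide F1. C-alkylation of tert-butyl nitroacetate with F1 (K2CO3, Bu4NI, DMF) gives the α-nitro ester F2, a doubly stabilised carbon acid of the class for which Tsuji–Trost macrocyclisation onto allylic acetates is established. Pd(PPh3)4 under high dilution, with the departing acetate as base, should then give the ring-closed α-nitro ester F3. CF3CO2H removes the tert-butyl group with spontaneous decarboxylation to deliver 20.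

Step 10. What may go wrong: erosion of simple diastereoselection at C8 if the aqueous Barbier addition leaks through an open transition state. Fallback setting out from 10 and 15 and coming back at 17: the 8-epimer of 16 F4 formed in the same coupling is separated and not discarded. Mitsunobu esterification with acetic acid (PPh3, DIAD, AcOH, toluene) inverts C8 and gives acetate 17 directly, so the stereocentre is corrected after, not during, the C–C bond formation and both epimers converge.

Step 15. What may go wrong: arrest of the reduction at the oxime of the hindered ring carbon, or migration of the C10=C14 or C4=C5 double bond into conjugation with the new ketone. Fallback setting out from 20 and coming back at 22: reduction with divalent tin thiolate (SnCl2, PhSH, Et3N, MeCN) should stop at the ketoxime F5. Transoximation to aqueous glyoxylic acid (NaOAc buffer, THF/H2O) then frees ketone 22 under weakly acidic conditions in which enolisation is slow.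

Further compounds
F1 | step 14 | dimethylamine adduct of bromide 17 (C11 epimers) | BrCCC(=C)C[C@H](OC(C)=O)[C@H]1C(CN(C)C)C(=O)O[C@@H]1C=C(COC(C)=O)COC(C)=O
F2 | step 14 | tert-butyl 2-nitro ester from C-alkylation of tert-butyl nitroacetate with F1 | CC(C)(C)OC(=O)C([N+](=O)[O-])CCC(=C)C[C@H](OC(C)=O)[C@H]1C(CN(C)C)C(=O)O[C@@H]1C=C(COC(C)=O)COC(C)=O
F3 | step 14 | macrocyclic tert-butyl 2-nitro-2-carboxylate (C2 quaternary) | C=C1CC(C(=O)OC(C)(C)C)([N+](=O)[O-])C/C(COC(C)=O)=C/[C@H]2OC(=O)C(CN(C)C)[C@@H]2[C@@H](OC(C)=O)C1
F4 | step 10 | 8-epimer of 16 | BrCCC(=C)C[C@@H](O)[C@H]1C(=C)C(=O)O[C@@H]1C=C(COC(C)=O)COC(C)=O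
F5 | step 15 | C2 ketoxime of 22 | C=C1CC(=NO)C/C(COC(C)=O)=C/[C@H]2OC(=O)C(CN(C)C)[C@@H]2[C@@H](OC(C)=O)C1
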